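The data stem from a simulated flask for an exercise, and the scatter is random.

I book this flask in gas refills, and I keep the ledger on starting material, the limiting reagent here: the gas is held, the charge is finite.

common to all: gas 1.8 mM (held)
- teal: starting material 0.055 M; run made earlier
- delta: starting material 0.050 M; time 5.0 min
- gamma: starting material 0.10 M; time 5.0 min
- beta: starting material 0.20 M; time 5.0 min

- teal (time / s: target / %): 15.0: 2.1; 30.0: 10.2; 50.0: 13.9; 60.0: 15.6; 80.0: 21.0; 90.0: 21.7; 120: 23.2

(each reading ± 1 percentage point)

- at the start none of the gas is in solution
- "hardly changes" means that all values lie within two and a half points (for a concentration: within two and a half percent of the largest)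

- amount of target at the end, in percent of the starting material charged for delta, gamma, beta, in this order
- how the row runs (hardly changes / rises, then falls / falls, then rises / falls all the way / rises all the way)

A refill is the dissolved pool of gas, c(gas) = 1.8 mM, and I assume one gas per target. The refill count, the charge of starting material divided by c(gas), is 27.8 for delta; it says how many turnovers of the pool that charge costs. In teal, the target entry at 120 s is 23.2% of the charge, worth 7.09 refills. Teal's readings from 15.0 s to 30.0 s show a pace of 0.297 mM/s, a reading with its scatter. Held that long, this pace would supply 19.8 refills, more than teal's target entry holds. So teal's flat stretch doesn't look like a gas shortage, and the rest of its ledger sits in entries nobody has read.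

As my estimate, that pace held over 5.0 min comes to 49.5 refills. Delta's bill is smaller, while the pace pays 89.1% of gamma's bill and 44.5% of beta's. I commit to a falling row, with target well under those shares. The forecast also falls: 31%, 21%, 13.5%, falls all the way, on the ground of “a loss that is higher order in starting material”; my reckoning gives shares of the bill, not its target values.

The flask gives 22.8%, 17.9%, 11.8%: falls all the way.

    starting material + reagent → target (k = 4.40 /M/s)
    2 starting material → self-condensation product (k = 0.0258 /M/s)
    gas ⇌ reagent, rate k3*(csat - [reagent]) (kL = 0.226 /s)
    target → over-reaction product (k = 0.00678 /s)

Delta's books close at 5.0 min with target 22.8%, over-reaction product 44.5%, self-condensation product 19.6% (counted as the starting material it holds) and starting material 13.1%. Target and over-reaction product together cost 18.7 of delta's 27.8 refills, and more of that stands as over-reaction product than as target. The delta run without the reaction of target to over-reaction product holds 67.3% target against 22.8%, the main reason for the shortfall, at 58% of what is missing. Beta paid 35.9 of its 111 refills, and there the same reaction is a part of the loss, taking 20 percentage points of target.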